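**Retrosynthetic overview**
- Target: an ent-drim-7-ene decalin (1R,4aR,8aR), a syn (S,S) sulfated carbinol/methyl pair, an E trisubstituted olefin and a hydroquinone. The last bond made is O–S (sulfation of the secondary alcohol), followed by unmasking of the silylated hydroquinone.
- ArCH2–CH= and =C–CH3 bonds: one-pot zirconium-catalysed methylalumination of a terminal alkyne and palladium-catalysed coupling with a 2,5-bis(silyloxy)benzyl chloride; this sets the E olefin.
- Bond between the carbinol carbon and the methyl-bearing carbon: lithiation–borylation of the decalin ethyl triisopropylbenzoate with a secondary boronic ester (itself made the same way), then C–B oxidation; this sets both side-chain stereocentres.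
- Decalin: ring A, then ring B, in one proton-initiated cascade from acyclic homofarnesyl triisopropylbenzoate (made from farnesol). This is the new catalytic enantioselective step. The arene ring is bought.

Assumption: the enantiomer of the imidodiphosphorimidate acid that gives the (1R,4aR,8aR) decalin is chosen by trial, and the target is delivered as the free hydrogen sulfate as drawn.

Notation: Dec = (1R,4aR,8aR)-2,5,5,8a-tetramethyl-1,4,4a,5,6,7,8,8a-octahydronaphthalen-1-yl; TIB = 2,4,6-triisopropylbenzoyl.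

**Step 1**
Reactants: 1 (2E,6E)-farnesol
Product: 2 (2E,6E)-farnesal
Conditions: MnO2 (activated), CH2Cl2, rt
Reagents that add atoms: none
Why: Activated manganese dioxide oxidises only the allylic alcohol (allylic alcohol oxidation) under neutral conditions, so the two E olefins are neither isomerised nor attacked.

**Step 2**
Reactants: 2 (2E,6E)-farnesal
Product: 3 (3E,7E)-4,8,12-trimethyltrideca-1,3,7,11-tetraene
Conditions: Ph3PCH3Br, KOtBu, THF, 0 °C → rt
Reagents that add atoms: methyltriphenylphosphonium bromide, C[P+](c1ccccc1)(c1ccccc1)c1ccccc1.[Br-]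
Why: Wittig methylenation with the non-stabilised ylide converts the enal into the terminal 1,3-diene without disturbing the existing E olefins.

**Step 3**
Reactants: 3 (3E,7E)-4,8,12-trimethyltrideca-1,3,7,11-tetraene
Product: 5 (3E,7E)-4,8,12-trimethyltrideca-3,7,11-trien-1-ol (homofarnesol), via B-alkyl-9-BBN adduct 4 (not isolated)
Conditions: 9-BBN-H, THF, 0 °C → rt; then NaOH, H2O2, H2O, 0 °C → rt
Reagents that add atoms: hydrogen peroxide, OO; 9-borabicyclo[3.3.1]nonane, B1C2CCCC1CCC2 (held in 4 only)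
Why: Brown hydroboration–oxidation: the bulky borane adds anti-Markovnikov to the only monosubstituted alkene (the diene terminus) much faster than to the trisubstituted olefins, and C–B oxidation gives the primary homoallylic alcohol.

**Step 4**
Reactants: 5 (3E,7E)-homofarnesol
Product: 6 (3E,7E)-4,8,12-trimethyltrideca-3,7,11-trien-1-yl 2,4,6-triisopropylbenzoate
Conditions: 2,4,6-triisopropylbenzoic acid, PPh3, DIAD, THF, 0 °C → rt
Reagents that add atoms: 2,4,6-triisopropylbenzoic acid, CC(C)c1cc(C(C)C)c(C(=O)O)c(C(C)C)c1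
Why: Mitsunobu esterification is the standard way to acylate a primary alcohol with this very hindered acid, and it leaves the triene untouched.

**Step 5 (new step)**
Reactants: 6 (3E,7E)-homofarnesyl 2,4,6-triisopropylbenzoate
Product: 7 2-Dec-ethyl 2,4,6-triisopropylbenzoate
Conditions: chiral imidodiphosphorimidate acid HN[P(=NSO2C6F5)(O2-3,3′-Ar2-BINOL)]2 (Ar = 9,9-dimethylfluoren-2-yl, 5 mol%; enantiomer chosen for the configuration of 7), (CF3)3COH, −30 °C
Reagents that add atoms: none
Why: Proposed new method: a confined, strongly acidic chiral imidodiphosphorimidate protonates the terminal isopropylidene inside its pocket while the all-E triene is folded chair–chair, so that two anti additions (Stork–Eschenmoser) close ring A and then ring B to the trans-decalin tertiary cation and set C4a, C8a and C1 in one event, the catalyst antipode selecting the (1R,4aR,8aR) face; because the shielded, non-nucleophilic triisopropylbenzoate cannot close an ether as a free hydroxyl would, the cascade should end by loss of the axial ring proton to the counter-anion to give the endocyclic trisubstituted olefin (any exocyclic isomer being re-protonated and funnelled to it); the closest known reaction types are the imidodiphosphorimidate-catalysed hydroxyl-terminated cyclisation of homofarnesol to ambrox, enantioselective Lewis-acid-assisted Brønsted acid polyene cyclisations, and the racemic superacid cyclisation of farnesyl esters to drim-7-enes.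

**Step 6**
Reactants: 8 (5-chloropent-1-yn-1-yl)trimethylsilane
Product: 10 4,4,5,5-tetramethyl-2-[5-(trimethylsilyl)pent-4-yn-1-yl]-1,3,2-dioxaborolane, via alkylmagnesium chloride 9 (not isolated)
Conditions: Mg, I2 (cat.), THF, reflux; then i-PrOBpin, −78 °C → rt; aq. HCl
Reagents that add atoms: 2-isopropoxy-4,4,5,5-tetramethyl-1,3,2-dioxaborolane, CC(C)OB1OC(C)(C)C(C)(C)O1; magnesium, [Mg] (held in 9 only)
Why: Grignard formation from the primary chloride and borylation with the isopropoxy boronate give the primary pinacol boronic ester, the silyl-capped alkyne being inert.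

**Step 7**
Reactants: 10 primary boronic ester; 11 ethyl 2,4,6-triisopropylbenzoate
Product: 14 4,4,5,5-tetramethyl-2-[(2S)-7-(trimethylsilyl)hept-6-yn-2-yl]-1,3,2-dioxaborolane, via lithiated benzoate 12 (not isolated), via boronate complex 13 (not isolated)
Conditions: 11, s-BuLi, (+)-sparteine, Et2O, −78 °C, 5 h; then 10, −78 °C → 35 °C, 16 h
Reagents that add atoms: sec-butyllithium, CCC(C)[Li] (lithium held in 12 and 13 only)
Why: Hoppe–Aggarwal lithiation–borylation (a Matteson-type 1,2-metallate rearrangement): (+)-sparteine-directed deprotonation gives the configurationally stable (R)-lithiated ester, borylation goes with retention, and the primary alkyl group migrates anti to the departing benzoate with inversion, which sets the methyl-bearing centre as S.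

**Step 8**
Reactants: 7 2-Dec-ethyl 2,4,6-triisopropylbenzoate; 14 (S)-secondary boronic ester
Product: 19 (2S,3S)-1-Dec-3-methyloct-7-yn-2-ol, via lithiated benzoate 15 (not isolated), via boronate complex 16 (not isolated), via secondary boronic ester 17 (not isolated), via silyl alkynol 18 (not isolated)
Conditions: 7, s-BuLi, (+)-sparteine, Et2O, −78 °C, 5 h; then 14, −78 °C → 40 °C; then NaOH, H2O2, THF/H2O, 0 °C → rt; then K2CO3, MeOH, rt
Reagents that add atoms: hydrogen peroxide, OO; sec-butyllithium, CCC(C)[Li] (lithium held in 15 and 16 only)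
Why: A second reagent-controlled lithiation–borylation: the (+)-sparteine-derived (R)-lithiated benzoate captures the secondary boronic ester with retention, the secondary alkyl group migrates with retention at its own centre and inversion at the carbenoid carbon, stereoretentive C–B oxidation gives the (2S,3S) syn alcohol, and K2CO3/MeOH removes the alkyne silyl group.

**Step 9**
Reactants: 20 2,5-dihydroxybenzaldehyde
Product: 21 2,5-bis[(tert-butyldimethylsilyl)oxy]benzaldehyde
Conditions: TBSCl, imidazole, DMF, rt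
Reagents that add atoms: tert-butyldimethylsilyl chloride, CC(C)(C)[Si](C)(C)Cl
Why: Imidazole-promoted silyl ether formation masks both phenols as fluoride-labile ethers that tolerate the later organoaluminium, palladium and sulfation chemistry.

**Step 10**
Reactants: 21 2,5-bis[(tert-butyldimethylsilyl)oxy]benzaldehyde
Product: 22 {2,5-bis[(tert-butyldimethylsilyl)oxy]phenyl}methanol
Conditions: i-Bu2AlH, CH2Cl2, −78 °C; aq. KNaC4H4O6
Reagents that add atoms: none
Why: Hydride reduction of the aldehyde at low temperature gives the benzylic alcohol, and the non-basic aluminium alkoxide avoids silyl migration from the ortho phenol oxygen.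

**Step 11**
Reactants: 22 {2,5-bis[(tert-butyldimethylsilyl)oxy]phenyl}methanol
Product: 23 2-(chloromethyl)-1,4-bis[(tert-butyldimethylsilyl)oxy]benzene
Conditions: PPh3, N-chlorosuccinimide, THF, 0 °C → rt
Reagents that add atoms: N-chlorosuccinimide, O=C1CCC(=O)N1Cl
Why: Appel-type chlorination converts the benzylic alcohol into the chloride under neutral conditions that spare the aryl silyl ethers.

**Step 12**
Reactants: 19 (2S,3S)-1-Dec-3-methyloct-7-yn-2-ol; 23 benzylic chloride
Product: 25 (2S,3S,7E)-9-{2,5-bis[(tert-butyldimethylsilyl)oxy]phenyl}-1-Dec-3,7-dimethylnon-7-en-2-ol, via alkenylalane 24 (not isolated)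
Conditions: AlMe3, Cp2ZrCl2 (25 mol%), CH2Cl2, 0 °C → rt; evaporate volatiles; then 23, Pd(PPh3)4 (5 mol%), THF, rt; aq. KNaC4H4O6
Reagents that add atoms: trimethylaluminium, C[Al](C)C
Why: Negishi zirconium-catalysed carboalumination adds methyl and aluminium syn across the terminal alkyne with methyl on the internal carbon, and the alkenylalane then couples with the benzylic chloride under zerovalent palladium catalysis (Negishi-type cross-coupling) with retention, fixing the E olefin, while the free hydroxyl rides through as its aluminium alkoxide.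

**Step 13**
Reactants: 25 bis-silylated alcohol
Product: 26 pyridinium (2S,3S,7E)-9-{2,5-bis[(tert-butyldimethylsilyl)oxy]phenyl}-1-Dec-3,7-dimethylnon-7-en-2-yl sulfate
Conditions: SO3·pyridine, pyridine, 40 °C
Reagents that add atoms: sulfur trioxide–pyridine complex, [O-]S(=O)(=O)[n+]1ccccc1
Why: O-Sulfation of the secondary alcohol forms only an O–S bond, so the carbinol configuration is retained, and the silyl-capped phenols and trisubstituted olefins do not react.

**Step 14**
Reactants: 26 pyridinium sulfate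
Product: 27 (2S,3S,7E)-9-(2,5-dihydroxyphenyl)-3,7-dimethyl-1-[(1R,4aR,8aR)-2,5,5,8a-tetramethyl-1,4,4a,5,6,7,8,8a-octahydronaphthalen-1-yl]non-7-en-2-yl hydrogen sulfate (CNP0358517.7)
Conditions: HF·pyridine, pyridine, THF (degassed), 0 °C → rt; then sulfonic acid cation-exchange resin (H+ form), MeOH, 0 °C
Reagents that add atoms: none
Why: Fluoride cleavage of the two aryl silyl ethers under buffered, mildly acidic conditions (which also protect the hydroquinone from air oxidation) leaves the alkyl sulfate and olefins intact, and cold cation exchange replaces pyridinium by a proton to give the hydrogen sulfate as drawn (kept cold and dilute; stored as its sodium salt).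

**Compound list**
1 | (2E,6E)-farnesol | CC(C)=CCC/C(C)=C/CC/C(C)=C/CO | starting material
2 | (2E,6E)-farnesal | CC(C)=CCC/C(C)=C/CC/C(C)=C/C=O | intermediate
3 | (3E,7E)-4,8,12-trimethyltrideca-1,3,7,11-tetraene | CC(C)=CCC/C(C)=C/CC/C(C)=C/C=C | intermediate
4 | 9-[(3E,7E)-4,8,12-trimethyltrideca-3,7,11-trien-1-yl]-9-borabicyclo[3.3.1]nonane | CC(C)=CCC/C(C)=C/CC/C(C)=C/CCB1C2CCCC1CCC2 | intermediate (not isolated)
5 | (3E,7E)-4,8,12-trimethyltrideca-3,7,11-trien-1-ol (homofarnesol) | CC(C)=CCC/C(C)=C/CC/C(C)=C/CCO | intermediate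
6 | (3E,7E)-4,8,12-trimethyltrideca-3,7,11-trien-1-yl 2,4,6-triisopropylbenzoate | CC(C)=CCC/C(C)=C/CC/C(C)=C/CCOC(=O)c1c(C(C)C)cc(C(C)C)cc1C(C)C | intermediate
7 | 2-[(1R,4aR,8aR)-2,5,5,8a-tetramethyl-1,4,4a,5,6,7,8,8a-octahydronaphthalen-1-yl]ethyl 2,4,6-triisopropylbenzoate | CC1=CC[C@@H]2C(C)(C)CCC[C@@]2(C)[C@@H]1CCOC(=O)c1c(C(C)C)cc(C(C)C)cc1C(C)C | intermediate
8 | (5-chloropent-1-yn-1-yl)trimethylsilane | C[Si](C)(C)C#CCCCCl | starting material
9 | [5-(trimethylsilyl)pent-4-yn-1-yl]magnesium chloride | C[Si](C)(C)C#CCCC[Mg]Cl | intermediate (not isolated)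
10 | 4,4,5,5-tetramethyl-2-[5-(trimethylsilyl)pent-4-yn-1-yl]-1,3,2-dioxaborolane | C[Si](C)(C)C#CCCCB1OC(C)(C)C(C)(C)O1 | intermediate
11 | ethyl 2,4,6-triisopropylbenzoate | CCOC(=O)c1c(C(C)C)cc(C(C)C)cc1C(C)C | starting material
12 | (1R)-1-lithioethyl 2,4,6-triisopropylbenzoate, (+)-sparteine-bound | C[C@@H]([Li])OC(=O)c1c(C(C)C)cc(C(C)C)cc1C(C)C | intermediate (not isolated)
13 | lithium {(1R)-1-[(2,4,6-triisopropylbenzoyl)oxy]ethyl}[5-(trimethylsilyl)pent-4-yn-1-yl](pinacolato)borate | C[C@@H]([B-]1(CCCC#C[Si](C)(C)C)OC(C)(C)C(C)(C)O1)OC(=O)c1c(C(C)C)cc(C(C)C)cc1C(C)C.[Li+] | intermediate (not isolated)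
14 | 4,4,5,5-tetramethyl-2-[(2S)-7-(trimethylsilyl)hept-6-yn-2-yl]-1,3,2-dioxaborolane | C[C@H](B1OC(C)(C)C(C)(C)O1)CCCC#C[Si](C)(C)C | intermediate
15 | (1R)-2-Dec-1-lithioethyl 2,4,6-triisopropylbenzoate, (+)-sparteine-bound | CC1=CC[C@@H]2C(C)(C)CCC[C@@]2(C)[C@@H]1C[C@@H]([Li])OC(=O)c1c(C(C)C)cc(C(C)C)cc1C(C)C | intermediate (not isolated)
16 | lithium {(1R)-2-Dec-1-[(2,4,6-triisopropylbenzoyl)oxy]ethyl}[(2S)-7-(trimethylsilyl)hept-6-yn-2-yl](pinacolato)borate | CC1=CC[C@@H]2C(C)(C)CCC[C@@]2(C)[C@@H]1C[C@@H]([B-]1(OC(C)(C)C(C)(C)O1)[C@@H](C)CCCC#C[Si](C)(C)C)OC(=O)c1c(C(C)C)cc(C(C)C)cc1C(C)C.[Li+] | intermediate (not isolated)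
17 | 2-[(2S,3S)-1-Dec-3-methyl-8-(trimethylsilyl)oct-7-yn-2-yl]-4,4,5,5-tetramethyl-1,3,2-dioxaborolane | CC1=CC[C@@H]2C(C)(C)CCC[C@@]2(C)[C@@H]1C[C@H](B1OC(C)(C)C(C)(C)O1)[C@@H](C)CCCC#C[Si](C)(C)C | intermediate (not isolated)
18 | (2S,3S)-1-Dec-3-methyl-8-(trimethylsilyl)oct-7-yn-2-ol | CC1=CC[C@@H]2C(C)(C)CCC[C@@]2(C)[C@@H]1C[C@H](O)[C@@H](C)CCCC#C[Si](C)(C)C | intermediate (not isolated)
19 | (2S,3S)-1-Dec-3-methyloct-7-yn-2-ol | CC1=CC[C@@H]2C(C)(C)CCC[C@@]2(C)[C@@H]1C[C@H](O)[C@@H](C)CCCC#C | intermediate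
20 | 2,5-dihydroxybenzaldehyde | O=Cc1cc(O)ccc1O | starting material
21 | 2,5-bis[(tert-butyldimethylsilyl)oxy]benzaldehyde | O=Cc1cc(O[Si](C)(C)C(C)(C)C)ccc1O[Si](C)(C)C(C)(C)C | intermediate
22 | {2,5-bis[(tert-butyldimethylsilyl)oxy]phenyl}methanol | OCc1cc(O[Si](C)(C)C(C)(C)C)ccc1O[Si](C)(C)C(C)(C)C | intermediate
23 | 2-(chloromethyl)-1,4-bis[(tert-butyldimethylsilyl)oxy]benzene | ClCc1cc(O[Si](C)(C)C(C)(C)C)ccc1O[Si](C)(C)C(C)(C)C | intermediate
24 | dimethylaluminium (2S,3S,7E)-1-Dec-8-(dimethylalumanyl)-3,7-dimethyloct-7-en-2-olate | CC1=CC[C@@H]2C(C)(C)CCC[C@@]2(C)[C@@H]1C[C@H](O[Al](C)C)[C@@H](C)CCC/C(C)=C/[Al](C)C | intermediate (not isolated)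
25 | (2S,3S,7E)-9-{2,5-bis[(tert-butyldimethylsilyl)oxy]phenyl}-1-Dec-3,7-dimethylnon-7-en-2-ol | CC1=CC[C@@H]2C(C)(C)CCC[C@@]2(C)[C@@H]1C[C@H](O)[C@@H](C)CCC/C(C)=C/Cc1cc(O[Si](C)(C)C(C)(C)C)ccc1O[Si](C)(C)C(C)(C)C | intermediate
26 | pyridinium (2S,3S,7E)-9-{2,5-bis[(tert-butyldimethylsilyl)oxy]phenyl}-1-Dec-3,7-dimethylnon-7-en-2-yl sulfate | CC1=CC[C@@H]2C(C)(C)CCC[C@@]2(C)[C@@H]1C[C@H](OS(=O)(=O)[O-])[C@@H](C)CCC/C(C)=C/Cc1cc(O[Si](C)(C)C(C)(C)C)ccc1O[Si](C)(C)C(C)(C)C.c1cc[nH+]cc1 | intermediate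
27 | (2S,3S,7E)-9-(2,5-dihydroxyphenyl)-3,7-dimethyl-1-[(1R,4aR,8aR)-2,5,5,8a-tetramethyl-1,4,4a,5,6,7,8,8a-octahydronaphthalen-1-yl]non-7-en-2-yl hydrogen sulfate | CC1=CC[C@@H]2C(C)(C)CCC[C@@]2(C)[C@@H]1C[C@H](OS(=O)(=O)O)[C@@H](C)CCC/C(C)=C/Cc1cc(O)ccc1O | target

**Totals**
Total step count: 14. Longest linear sequence: 9 steps (1, 2, 3, 4, 5, 8, 12, 13, 14).

**Three steps most likely to fail, with fallbacks**

Step 5 (the proposed new cyclisation). Risks are incomplete bicyclisation, wrong olefin position or low enantioselectivity. The fallback uses known chemistry, sets out from 6 and comes back at 7. Ester 6 is cyclised without asymmetric induction under the long-established superacid conditions for farnesyl-type esters (FSO3H, 2-nitropropane, −78 °C, Et3N quench), which give the trans-fused drim-7-ene skeleton as a racemate. This is 7 together with its mirror image, 2-[(1S,4aS,8aS)-2,5,5,8a-tetramethyl-1,4,4a,5,6,7,8,8a-octahydronaphthalen-1-yl]ethyl 2,4,6-triisopropylbenzoate F1. Minor olefin isomers are removed on AgNO3-impregnated silica, and the enantiomers are separated by preparative chiral supercritical-fluid chromatography on an amylose tris(3,5-dimethylphenylcarbamate) phase (the aryl ester is the UV handle). Ester 7 is carried on and F1 is set aside.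

Step 8 (coupling of two hindered partners by lithiation–borylation). Risks are slow boronate-complex formation or migration, or eroded diastereoselectivity. The fallback sets out from 7 and comes back at 18, which is then desilylated by the closing K2CO3/MeOH operation of step 8 to give 19. It runs as follows:
- Reductive ester cleavage (LiAlH4, THF, reflux) gives 2-Dec-ethan-1-ol F2.
- Dess–Martin oxidation gives 2-Dec-acetaldehyde F3.
- An Evans syn-aldol reaction with commercial (R)-4-benzyl-3-propionyl-1,3-oxazolidin-2-one (n-Bu2BOTf, i-Pr2NEt, CH2Cl2, −78 → 0 °C) sets both stereocentres under auxiliary control, giving (4R)-4-benzyl-3-[(2R,3S)-4-Dec-3-hydroxy-2-methylbutanoyl]-1,3-oxazolidin-2-one F4.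
- LiBH4 releases (2S,3S)-4-Dec-2-methylbutane-1,3-diol F5.
- Selective primary tosylation (TsCl, pyridine, 0 °C) gives (2S,3S)-4-Dec-3-hydroxy-2-methylbutyl 4-methylbenzenesulfonate F6.
- Li2CuCl4-catalysed coupling with excess [4-(trimethylsilyl)but-3-yn-1-yl]magnesium bromide F7 (from the commercial bromide and Mg) forms the remaining C–C bond and gives 18.

Step 12 (carboalumination and benzylation). The risk is that the electron-rich benzylic chloride ionises or homocouples in the presence of Lewis-acidic aluminium, or that methyl transfers instead of alkenyl. The fallback sets out from 19 and comes back at 25, with the polarity of the coupling reversed. Alkyne 19 is carboaluminated as before to 24, which is quenched with I2 (THF, −30 °C) to give (2S,3S,7E)-1-Dec-8-iodo-3,7-dimethyloct-7-en-2-ol F8. Chloride 23 is converted with Zn dust and LiCl (THF, rt) into {2,5-bis[(tert-butyldimethylsilyl)oxy]benzyl}zinc chloride F9. A Negishi coupling of F8 with excess F9 (Pd(OAc)2, SPhos, THF, rt) then gives 25 with retention of the E geometry.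

**Further compounds**
F1 | step 5 | 2-[(1S,4aS,8aS)-2,5,5,8a-tetramethyl-1,4,4a,5,6,7,8,8a-octahydronaphthalen-1-yl]ethyl 2,4,6-triisopropylbenzoate | CC1=CC[C@H]2C(C)(C)CCC[C@]2(C)[C@H]1CCOC(=O)c1c(C(C)C)cc(C(C)C)cc1C(C)C
F2 | step 8 | 2-[(1R,4aR,8aR)-2,5,5,8a-tetramethyl-1,4,4a,5,6,7,8,8a-octahydronaphthalen-1-yl]ethan-1-ol | CC1=CC[C@@H]2C(C)(C)CCC[C@@]2(C)[C@@H]1CCO
F3 | step 8 | 2-[(1R,4aR,8aR)-2,5,5,8a-tetramethyl-1,4,4a,5,6,7,8,8a-octahydronaphthalen-1-yl]acetaldehyde | CC1=CC[C@@H]2C(C)(C)CCC[C@@]2(C)[C@@H]1CC=O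
F4 | step 8 | (4R)-4-benzyl-3-{(2R,3S)-3-hydroxy-2-methyl-4-[(1R,4aR,8aR)-2,5,5,8a-tetramethyl-1,4,4a,5,6,7,8,8a-octahydronaphthalen-1-yl]butanoyl}-1,3-oxazolidin-2-one | CC1=CC[C@@H]2C(C)(C)CCC[C@@]2(C)[C@@H]1C[C@H](O)[C@@H](C)C(=O)N1C(=O)OC[C@H]1Cc1ccccc1
F5 | step 8 | (2S,3S)-2-methyl-4-[(1R,4aR,8aR)-2,5,5,8a-tetramethyl-1,4,4a,5,6,7,8,8a-octahydronaphthalen-1-yl]butane-1,3-diol | CC1=CC[C@@H]2C(C)(C)CCC[C@@]2(C)[C@@H]1C[C@H](O)[C@@H](C)CO
F6 | step 8 | (2S,3S)-3-hydroxy-2-methyl-4-[(1R,4aR,8aR)-2,5,5,8a-tetramethyl-1,4,4a,5,6,7,8,8a-octahydronaphthalen-1-yl]butyl 4-methylbenzenesulfonate | CC1=CC[C@@H]2C(C)(C)CCC[C@@]2(C)[C@@H]1C[C@H](O)[C@@H](C)COS(=O)(=O)c1ccc(C)cc1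
F7 | step 8 | [4-(trimethylsilyl)but-3-yn-1-yl]magnesium bromide | C[Si](C)(C)C#CCC[Mg]Br
F8 | step 12 | (2S,3S,7E)-8-iodo-3,7-dimethyl-1-[(1R,4aR,8aR)-2,5,5,8a-tetramethyl-1,4,4a,5,6,7,8,8a-octahydronaphthalen-1-yl]oct-7-en-2-ol | CC1=CC[C@@H]2C(C)(C)CCC[C@@]2(C)[C@@H]1C[C@H](O)[C@@H](C)CCC/C(C)=C/I
F9 | step 12 | {2,5-bis[(tert-butyldimethylsilyl)oxy]benzyl}zinc chloride | Cl[Zn]Cc1cc(O[Si](C)(C)C(C)(C)C)ccc1O[Si](C)(C)C(C)(C)C
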